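## Retrosynthetic overview

- (+)-Myristinin A ⇐ its 7,4'-di-O-benzyl ether; the two benzyl ethers are removed last by hydrogenolysis.
- Di-O-benzyl ether ⇐ one cationic cascade that disconnects the C4–aryl bond (Friedel–Crafts) and the C2–C3 bond (Prins closure of pyran ring C) together. This leads back to an O-aryl O-pivaloyl acetal of 4-(benzyloxy)benzaldehyde with 5-(benzyloxy)-2-vinylphenol, plus lauroylphloroglucinol.
- Acetal ⇐ 5-(benzyloxy)-2-vinylphenol (Wittig on the salicylaldehyde) + 4-(benzyloxy)benzaldehyde + pivaloyl chloride; lauroylphloroglucinol ⇐ phloroglucinol + dodecanoyl chloride.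
- Ring order: rings A, B and the phloroglucinol ring are bought; pyran ring C is the only ring made, and it is closed in the key step.
- Enabling feature: O1 and the para-oxygenated ring B both sit on C2, so C2 can be an aryl-oxocarbenium carbon. C4 is benzylic to ring A with the C7 oxygen para and O1 ortho to C4a, so the cation left at C4 after C2–C3 bond formation is a stabilised flavan-4-yl cation, the species the presumed biosynthesis joins to the acylphloroglucinol. The C3 methylene is then simply the terminus of a vinyl group on ring A.

Key step: step 4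

Remark: "IDPi acid" is the confined imidodiphosphorimidate HN[P(=NSO2CF3)(binaphthyl-2,2'-diolate)]2 built from a single enantiomer of 3,3'-bis[3,5-bis(trifluoromethyl)phenyl]-1,1'-bi-2-naphthol. Its sense of induction on this substrate cannot be predicted, so the enantiomer of the acid is chosen after a first run shows which is the one giving the 2S product.

## Route

Step 1
Reactants: 1 4-(benzyloxy)-2-hydroxybenzaldehyde
Product: 2 5-(benzyloxy)-2-ethenylphenol
Conditions: Ph3PCH3Br (2.5 equiv), KOtBu (2.5 equiv), THF, 0 °C → rt
Reagents that add atoms: methyltriphenylphosphonium bromide, C[P+](c1ccccc1)(c1ccccc1)c1ccccc1.[Br-]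
Why: Wittig methylenation with excess ylide, the first equivalent of which only deprotonates the phenol, turns the aldehyde into the vinyl group that later supplies C3 and C4; no stereocentre is formed.

Step 2
Reactants: 2 5-(benzyloxy)-2-ethenylphenol; 3 4-(benzyloxy)benzaldehyde
Product: 5 [4-(benzyloxy)phenyl][5-(benzyloxy)-2-ethenylphenoxy]methyl pivalate (racemic), via α-chloro pivalate 4 (not isolated)
Conditions: 3, PivCl, ZnCl2 (2 mol %), CH2Cl2, 0 °C → rt; then 2, iPr2NEt, −20 °C → rt; chromatography on Et3N-buffered silica
Reagents that add atoms: pivaloyl chloride, CC(C)(C)C(=O)Cl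
Why: ZnCl2-catalysed addition of an acyl chloride across an aldehyde gives the α-chloroalkyl ester 4, which alkylates the phenol oxygen of 2 by SN1-type substitution at the doubly donor-stabilised carbon (O-acyloxyalkylation of a phenol) while the bulky pivaloyl carbonyl resists acyl transfer; the acetal carbon forms racemic and is erased on purpose in step 4.

Step 3
Reactants: 6 phloroglucinol; 7 dodecanoyl chloride
Product: 8 1-(2,4,6-trihydroxyphenyl)dodecan-1-one
Conditions: AlCl3 (4 equiv), PhNO2/CH2Cl2, 0 → 50 °C; aq. HCl
Reagents that add atoms: none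
Why: Friedel–Crafts acylation of phloroglucinol should stop after one C-acylation because the hydrogen-bonded aryl ketone deactivates the ring, and any O-acyl product is funnelled to the ketone by Fries rearrangement under the same conditions; no stereocentre.

Step 4
Reactants: 5 [4-(benzyloxy)phenyl][5-(benzyloxy)-2-ethenylphenoxy]methyl pivalate; 8 1-(2,4,6-trihydroxyphenyl)dodecan-1-one
Product: 11 7,4'-di-O-benzyl-myristinin A (2S,4R), via oxocarbenium ion 9 (not isolated), via flavan-4-yl cation 10 (not isolated)
Conditions: 8 (3 equiv), IDPi acid (5 mol %, the enantiomer that gives (2S)-10), CH2Cl2/PhMe, −60 °C, slow addition of 5; then Et3N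
Reagents that add atoms: none
Why: Proposed new method: the chiral acid protonates the pivalate carbonyl of 5 and pivalic acid leaves (carboxylate is a better nucleofuge than the phenoxide, so only the O-aryl oxocarbenium 9 forms), the terminal carbon of the ortho vinyl group attacks the oxocarbenium carbon in a Prins cyclization that forms the C2–C3 bond, and the resulting flavan-4-yl cation 10 is captured at C4 by a free ring carbon of 8 in a Friedel–Crafts alkylation that returns the proton to the catalyst. The closest known reaction types are the confined imidodiphosphorimidate-catalysed asymmetric Prins cyclization of aldehydes with homoallylic alcohols, the Lewis-acid Prins/Friedel–Crafts cascade of α-acyloxy ethers, and the acid-mediated coupling of flavan-4-ols with acylphloroglucinols; new is a 2-vinylphenol-derived acetal cyclizing under chiral counter-anion control. The pyran ring closes in a 6-endo-trig mode, the 5-exo alternative being excluded because it would place the charge on a primary carbon. C2 (S) is set by the chiral counter-anion in the enantio-determining C–C bond formation (catalyst control), and C4 (R) by the substrate, because the arene adds pseudo-axially to the half-chair cation on the face carrying the axial C2 hydrogen, trans to the pseudo-equatorial C2 aryl group. The step needs cyclization to outrun intermolecular capture of 9 and needs mono-alkylation of 8; the first is secured by the electron-rich para-benzyloxy styrene held ortho to the oxocarbenium oxygen, the second by the excess of 8, whose two free positions are equivalent. Low temperature and slow addition keep the acid concentration low, so that neither the styrene is protonated nor the benzylic C2–O bond of 11 ionised.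

Step 5
Reactants: 11 7,4'-di-O-benzyl-myristinin A
Product: 12 (+)-myristinin A
Conditions: H2 (1 atm), Pd/C (10 %), EtOAc/MeOH, rt
Reagents that add atoms: none
Why: Hydrogenolysis of the two aryl benzyl ethers over Pd/C should be faster than cleavage of the cyclic benzylic C2–O bond or reduction of the chelated aryl ketone, and neither stereocentre is touched under these neutral conditions.

## Compound list

1 | 4-(benzyloxy)-2-hydroxybenzaldehyde | O=Cc1ccc(OCc2ccccc2)cc1O | starting material
2 | 5-(benzyloxy)-2-ethenylphenol | C=Cc1ccc(OCc2ccccc2)cc1O | intermediate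
3 | 4-(benzyloxy)benzaldehyde | O=Cc1ccc(OCc2ccccc2)cc1 | starting material
4 | chloro[4-(benzyloxy)phenyl]methyl pivalate (racemic, not isolated) | CC(C)(C)C(=O)OC(Cl)c1ccc(OCc2ccccc2)cc1 | intermediate
5 | [4-(benzyloxy)phenyl][5-(benzyloxy)-2-ethenylphenoxy]methyl pivalate (racemic) | C=Cc1ccc(OCc2ccccc2)cc1OC(OC(=O)C(C)(C)C)c1ccc(OCc2ccccc2)cc1 | intermediate
6 | phloroglucinol (benzene-1,3,5-triol) | Oc1cc(O)cc(O)c1 | starting material
7 | dodecanoyl chloride | CCCCCCCCCCCC(=O)Cl | starting material
8 | 1-(2,4,6-trihydroxyphenyl)dodecan-1-one | CCCCCCCCCCCC(=O)c1c(O)cc(O)cc1O | intermediate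
9 | [4-(benzyloxy)benzylidene][5-(benzyloxy)-2-ethenylphenyl]oxonium, ion pair with the chiral anion (not isolated) | C=Cc1ccc(OCc2ccccc2)cc1[O+]=Cc1ccc(OCc2ccccc2)cc1 | intermediate
10 | (2S)-7-(benzyloxy)-2-[4-(benzyloxy)phenyl]chroman-4-ylium, flavan-4-yl cation (not isolated) | [CH+]1C[C@@H](c2ccc(OCc3ccccc3)cc2)Oc2cc(OCc3ccccc3)ccc21 | intermediate
11 | 1-{3-[(2S,4R)-7-(benzyloxy)-2-[4-(benzyloxy)phenyl]chroman-4-yl]-2,4,6-trihydroxyphenyl}dodecan-1-one | CCCCCCCCCCCC(=O)c1c(O)cc(O)c([C@@H]2C[C@@H](c3ccc(OCc4ccccc4)cc3)Oc3cc(OCc4ccccc4)ccc32)c1O | intermediate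
12 | (+)-myristinin A, 1-{2,4,6-trihydroxy-3-[(2S,4R)-7-hydroxy-2-(4-hydroxyphenyl)chroman-4-yl]phenyl}dodecan-1-one | CCCCCCCCCCCC(=O)c1c(O)cc(O)c([C@@H]2C[C@@H](c3ccc(O)cc3)Oc3cc(O)ccc32)c1O | target

## Step count and risks

Total step count: 5. Longest linear sequence: 4 steps (1 → 2 → 5 → 11 → 12).

**Step 4 (Proposed new method).** What may go wrong is poor facial discrimination at the oxocarbenium carbon inside the ion pair, giving low enantioselectivity; premature protonation of the styrene before the acetal ionises is the second concern. The fallback uses only known chemistry, sets out from 3 and comes back at 11. Claisen–Schmidt condensation of 3 with commercial 1-[4-(benzyloxy)-2-hydroxyphenyl]ethanone (KOH, EtOH) should give (E)-1-[4-(benzyloxy)-2-hydroxyphenyl]-3-[4-(benzyloxy)phenyl]prop-2-en-1-one F1. Oxa-Michael closure (NaOAc, EtOH, reflux) should give racemic 7-(benzyloxy)-2-[4-(benzyloxy)phenyl]chroman-4-one F2. Asymmetric transfer hydrogenation run as a kinetic resolution (RuCl(p-cymene)[TsDPEN], with the ligand enantiomer that reduces the 2S ketone, HCO2H/Et3N) should give (2S,4S)-7-(benzyloxy)-2-[4-(benzyloxy)phenyl]chroman-4-ol F3, which is separated from the unreacted ketone. Treatment of F3 with 8 and BF3·OEt2 in CH2Cl2/dioxane at 0 °C ionises it to the same cation 10 and should give 11 with the same trans selectivity.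

**Step 2.** What may go wrong is O-acylation of the phenol by pivaloyl chloride released from an unfavourable aldehyde/acyl chloride equilibrium, or ionisation of the product on silica. The fallback sets out from 2 and comes back at 11. Esterification of 2 with 4-(benzyloxy)benzoyl chloride (Et3N, DMAP, CH2Cl2) should give 5-(benzyloxy)-2-ethenylphenyl 4-(benzyloxy)benzoate F4. Reductive acetylation ((i-Bu)2AlH, CH2Cl2, −78 °C; then Ac2O, pyridine, DMAP, −78 → −20 °C) should give [4-(benzyloxy)phenyl][5-(benzyloxy)-2-ethenylphenoxy]methyl acetate F5. F5 is used in step 4 in place of 5, ionises to the same oxocarbenium 9 and should deliver 11.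

**Step 5.** What may go wrong is hydrogenolytic opening of the benzylic C2–O bond of the pyran ring competing with O-debenzylation, or stalling by catalyst poisoning. The fallback sets out from 11 and comes back at 12: Lewis-acid dealkylation with BCl3 and pentamethylbenzene as cation scavenger (CH2Cl2, −78 °C) should remove both benzyl groups without hydrogen. It makes no new compound, entered below as none F0.

## Further compounds

F1 | step 4 | (E)-1-[4-(benzyloxy)-2-hydroxyphenyl]-3-[4-(benzyloxy)phenyl]prop-2-en-1-one | O=C(/C=C/c1ccc(OCc2ccccc2)cc1)c1ccc(OCc2ccccc2)cc1O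
F2 | step 4 | racemic 7-(benzyloxy)-2-[4-(benzyloxy)phenyl]chroman-4-one | O=C1CC(c2ccc(OCc3ccccc3)cc2)Oc2cc(OCc3ccccc3)ccc21
F3 | step 4 | (2S,4S)-7-(benzyloxy)-2-[4-(benzyloxy)phenyl]chroman-4-ol | O[C@H]1C[C@@H](c2ccc(OCc3ccccc3)cc2)Oc2cc(OCc3ccccc3)ccc21
F4 | step 2 | 5-(benzyloxy)-2-ethenylphenyl 4-(benzyloxy)benzoate | C=Cc1ccc(OCc2ccccc2)cc1OC(=O)c1ccc(OCc2ccccc2)cc1
F5 | step 2 | [4-(benzyloxy)phenyl][5-(benzyloxy)-2-ethenylphenoxy]methyl acetate (racemic) | C=Cc1ccc(OCc2ccccc2)cc1OC(OC(C)=O)c1ccc(OCc2ccccc2)cc1
F0 | step 5 | none | none
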